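**Retrosynthetic overview**
- The target is a depside. The last two operations are hydrogenolysis of a benzyl ester on ring A and O-methylation of the C4' phenol on ring B.
- The strategy rests on ring B: its carboxyl carbon C1' lies between the methoxy carbon C2' and the propyl carbon C6', with a second oxygen at C4'. This is the footprint of a CH2=C(O)–CH=C(O)2 diene (C2'–C5') laid on a propyl-substituted ynoate (C1', C6').
- Ring B is therefore opened by retro-[4+2] across C1'–C2' and C5'–C6', giving the ring A aryl hex-2-ynoate 9 and the silyloxy ketene-acetal diene 2.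
- Ester 9 comes from phenol 7 and hex-2-ynoic acid. Ring A has the same footprint (C1 carboxyl between C2 methoxy and C6 pentyl, oxygen at C4) and is made from benzyl oct-2-ynoate and the same diene.
- Order of ring formation: ring A (step 3), then ring B on the preformed ester (step 5).

Key step: step 5

Remark: 4,4-dimethoxybut-3-en-2-one, oct-2-ynoic acid and hex-2-ynoic acid are taken as purchasable. Ring A is built by the same benzannulation as ring B, so that the key precursor is reached in three operations from oct-2-ynoic acid.

**Step 1**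
Reactants: 1 4,4-dimethoxybut-3-en-2-one
Product: 2 1,1-dimethoxy-3-(trimethylsilyloxy)buta-1,3-diene
Conditions: Me3SiCl, Et3N, ZnCl2 (cat.), Et2O, rt; filtration under Ar, distillation under reduced pressure
Reagents that add atoms: chlorotrimethylsilane, C[Si](C)(C)Cl
Why: Silyl enol ether formation by soft enolization, in which the methyl ketone is the only enolizable position, so O-silylation can give only the cross-conjugated 2-silyloxydiene.

**Step 2**
Reactants: 3 oct-2-ynoic acid
Product: 4 benzyl oct-2-ynoate
Conditions: BnBr, KHCO3, DMF, rt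
Reagents that add atoms: benzyl bromide, BrCc1ccccc1
Why: Carboxylate O-alkylation (SN2) under bicarbonate conditions is mild enough to avoid isomerization of the conjugated alkyne to an allenoate.

**Step 3**
Reactants: 4 benzyl oct-2-ynoate; 2 1,1-dimethoxy-3-(trimethylsilyloxy)buta-1,3-diene (2.5 equiv)
Product: 7 benzyl 4-hydroxy-2-methoxy-6-pentylbenzoate, via cyclohexa-1,4-diene adduct 5 (not isolated), via aryl trimethylsilyl ether 6 (not isolated)
Conditions: xylene, 130 °C, sealed tube, Ar; then 0.5 M HCl, THF, rt
Reagents that add atoms: none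
Why: Diels–Alder benzannulation of a 1,1-dialkoxy-3-silyloxybutadiene with an alkyl 2-alkynoate, a known route to 2-alkoxy-4-hydroxy-6-alkylbenzoates, in which the diene CH2 terminus bonds to the pentyl-bearing β-carbon and the ketene acetal carbon to the α-carbon, after which loss of methanol aromatizes adduct 5 and dilute acid cleaves silyl ether 6, so that ring A should emerge with methoxy at C2, free hydroxyl at C4 and pentyl at C6.

**Step 4**
Reactants: 7 benzyl 4-hydroxy-2-methoxy-6-pentylbenzoate; 8 hex-2-ynoic acid
Product: 9 benzyl 4-(hex-2-ynoyloxy)-2-methoxy-6-pentylbenzoate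
Conditions: DCC, DMAP (cat.), CH2Cl2, 0 °C to rt
Reagents that add atoms: none
Why: Steglich esterification of an unhindered 2-alkynoic acid with the single free phenol of 7, a standard way to make aryl alkynoates, run cold to suppress addition of DMAP to the triple bond.

**Step 5 (key step)**
Reactants: 9 benzyl 4-(hex-2-ynoyloxy)-2-methoxy-6-pentylbenzoate; 2 1,1-dimethoxy-3-(trimethylsilyloxy)buta-1,3-diene (3 equiv)
Product: 12 benzyl 4-[(4-hydroxy-2-methoxy-6-propylbenzoyl)oxy]-2-methoxy-6-pentylbenzoate, via cyclohexa-1,4-diene adduct 10 (not isolated), via aryl trimethylsilyl ether 11 (not isolated)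
Conditions: toluene, 110 °C, sealed tube, Ar; then 0.5 M HCl, THF, 0 °C to rt
Reagents that add atoms: none
Why: In a normal-electron-demand Diels–Alder addition the electron-rich diene 2, whose largest HOMO coefficient is at the CH2 terminus, adds across the triple bond of 9, whose largest LUMO coefficient is at the propyl-bearing β-carbon, either concertedly but asynchronously or through a Michael-type zwitterion that collapses to the same ring, forming C5'–C6' and C1'–C2' to give cyclohexa-1,4-diene 10. Loss of methanol from the ketal carbon of 10 aromatizes ring B to silyl ether 11, and dilute acid cleaves the O–Si bond to phenol 12. The closest known reaction type is the benzannulation of 1,1-dialkoxy-3-silyloxybuta-1,3-dienes with alkyl 2-alkynoates to 2-alkoxy-4-hydroxy-6-alkylbenzoates, applied here to an aryl ester, whose more electron-poor carbonyl should lower the alkyne LUMO and speed the addition relative to step 3. Ring B is closed by an intermolecular [4+2] cycloaddition that makes both ring bonds in one operation, and no stereocentre arises because the adduct aromatizes. The step needs regioselectivity, which the matched polarization secures (methoxy at C2' beside the carboxyl carbon, propyl at C6', hydroxyl at C4'), and chemoselectivity, which follows from 9 holding a single alkyne and two ester carbonyls that a ketene acetal should not attack without a Lewis acid. The excess of 2 also traps the methanol released, so that it should not cleave the aryl ester.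

**Step 6**
Reactants: 12 benzyl 4-[(4-hydroxy-2-methoxy-6-propylbenzoyl)oxy]-2-methoxy-6-pentylbenzoate
Product: 13 benzyl 4-[(2,4-dimethoxy-6-propylbenzoyl)oxy]-2-methoxy-6-pentylbenzoate
Conditions: MeI, K2CO3, acetone, 40 °C
Reagents that add atoms: iodomethane, CI
Why: Williamson ether synthesis on the only free phenol, with both ester carbonyls shielded by two ortho substituents against attack by the phenoxide.

**Step 7**
Reactants: 13 benzyl 4-[(2,4-dimethoxy-6-propylbenzoyl)oxy]-2-methoxy-6-pentylbenzoate
Product: 14 4-[(2,4-dimethoxy-6-propylbenzoyl)oxy]-2-methoxy-6-pentylbenzoic acid (target)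
Conditions: H2 (1 atm), Pd/C (10 wt%), EtOAc, rt
Reagents that add atoms: none
Why: Catalytic hydrogenolysis cleaves the benzylic C–O bond of the benzyl ester under neutral conditions, while the aryl ester link and the aryl methyl ethers have no hydrogenolysable bond.

**Compound list**
1 | 4,4-dimethoxybut-3-en-2-one | CC(=O)C=C(OC)OC | starting material
2 | 1,1-dimethoxy-3-(trimethylsilyloxy)buta-1,3-diene | C=C(O[Si](C)(C)C)C=C(OC)OC | intermediate
3 | oct-2-ynoic acid | CCCCCC#CC(=O)O | starting material
4 | benzyl oct-2-ynoate | CCCCCC#CC(=O)OCc1ccccc1 | intermediate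
5 | benzyl 6,6-dimethoxy-2-pentyl-4-(trimethylsilyloxy)cyclohexa-1,4-diene-1-carboxylate | CCCCCC1=C(C(=O)OCc2ccccc2)C(OC)(OC)C=C(O[Si](C)(C)C)C1 | intermediate
6 | benzyl 2-methoxy-6-pentyl-4-(trimethylsilyloxy)benzoate | CCCCCc1cc(O[Si](C)(C)C)cc(OC)c1C(=O)OCc1ccccc1 | intermediate
7 | benzyl 4-hydroxy-2-methoxy-6-pentylbenzoate | CCCCCc1cc(O)cc(OC)c1C(=O)OCc1ccccc1 | intermediate
8 | hex-2-ynoic acid | CCCC#CC(=O)O | starting material
9 | benzyl 4-(hex-2-ynoyloxy)-2-methoxy-6-pentylbenzoate | CCCCCc1cc(OC(=O)C#CCCC)cc(OC)c1C(=O)OCc1ccccc1 | intermediate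
10 | benzyl 4-{[6,6-dimethoxy-2-propyl-4-(trimethylsilyloxy)cyclohexa-1,4-diene-1-carbonyl]oxy}-2-methoxy-6-pentylbenzoate | CCCCCc1cc(OC(=O)C2=C(CCC)CC(O[Si](C)(C)C)=CC2(OC)OC)cc(OC)c1C(=O)OCc1ccccc1 | intermediate
11 | benzyl 2-methoxy-4-{[2-methoxy-6-propyl-4-(trimethylsilyloxy)benzoyl]oxy}-6-pentylbenzoate | CCCCCc1cc(OC(=O)c2c(CCC)cc(O[Si](C)(C)C)cc2OC)cc(OC)c1C(=O)OCc1ccccc1 | intermediate
12 | benzyl 4-[(4-hydroxy-2-methoxy-6-propylbenzoyl)oxy]-2-methoxy-6-pentylbenzoate | CCCCCc1cc(OC(=O)c2c(CCC)cc(O)cc2OC)cc(OC)c1C(=O)OCc1ccccc1 | intermediate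
13 | benzyl 4-[(2,4-dimethoxy-6-propylbenzoyl)oxy]-2-methoxy-6-pentylbenzoate | CCCCCc1cc(OC(=O)c2c(CCC)cc(OC)cc2OC)cc(OC)c1C(=O)OCc1ccccc1 | intermediate
14 | 4-[(2,4-dimethoxy-6-propylbenzoyl)oxy]-2-methoxy-6-pentylbenzoic acid | CCCCCc1cc(OC(=O)c2c(CCC)cc(OC)cc2OC)cc(OC)c1C(=O)O | target

**Total step count:** 7
**Longest linear sequence:** 6 steps (steps 2 to 7; the diene branch through steps 1 and 3 to 7 is equally long)

**Steps most likely to fail**

1. Step 5 (key cycloaddition). The β-propyl ynoate may add so slowly that the diene decomposes or oligomerizes first, and the methanol released, or the ketene acetal itself, may cleave the activated aryl ester before ring B has formed. The fallback brings ring B in as a finished acid and makes the depside bond last; it sets out from phenol 7 and comes back at 13.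
   - Purchased 1,3-dimethoxy-5-propylbenzene F1 is brominated with N-bromosuccinimide in MeCN, para to one methoxy group and ortho to the propyl group, to give 2-bromo-1,5-dimethoxy-3-propylbenzene F2.
   - Bromine–lithium exchange (n-BuLi, THF, −78 °C) gives (2,4-dimethoxy-6-propylphenyl)lithium F3, which is quenched with CO2 and acidified to 2,4-dimethoxy-6-propylbenzoic acid F4.
   - Trifluoroacetic anhydride in toluene at rt converts F4 into 2,4-dimethoxy-6-propylbenzoic trifluoroacetic anhydride F5, whose hindered, electron-rich aroyl group is transferred to the phenol of 7 to give 13. Step 7 then follows.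

2. Step 3 (ring A benzannulation). The β-pentyl benzyl ynoate is a weak dienophile, so thermal loss or adventitious hydrolysis of the diene may outrun the cycloaddition and leave low conversion. The fallback makes ring A from a resorcinol with no cycloaddition. It sets out from none of the numbered compounds (purchased olivetol F6 takes the place of 3 and 4) and comes back at 7.
   - Olivetol F6 is ortho-carboxylated in a Kolbe–Schmitt-type reaction with CH3OMgOCO2CH3 (DMF, 120 °C, then HCl) to 2,4-dihydroxy-6-pentylbenzoic acid F7.
   - BnBr and KHCO3 in DMF give benzyl 2,4-dihydroxy-6-pentylbenzoate F8.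
   - The non-chelated C4 hydroxyl is silylated (chlorotriisopropylsilane, imidazole, CH2Cl2) to benzyl 2-hydroxy-6-pentyl-4-(triisopropylsilyloxy)benzoate F9.
   - The hydrogen-bonded C2 hydroxyl is methylated (MeI, K2CO3, acetone, reflux) to benzyl 2-methoxy-6-pentyl-4-(triisopropylsilyloxy)benzoate F10.
   - Tetrabutylammonium fluoride buffered with acetic acid in THF removes the silyl group to give 7.

3. Step 4 (esterification). Rearrangement of the O-acylisourea to an N-acylurea, or conjugate addition of DMAP to the activated ynoate, may consume the acid before the moderately nucleophilic phenol is acylated. The fallback uses a preformed acyl chloride and no carbodiimide or nucleophilic catalyst; it sets out from 8 and comes back at 9.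
   - Acid 8 is treated with 1-chloro-N,N,2-trimethylprop-1-en-1-amine in CH2Cl2 at 0 °C, which gives hex-2-ynoyl chloride F11 under neutral conditions.
   - F11 is added to 7 and Et3N in CH2Cl2 at −20 °C to give 9.

**Further compounds**
F1 | step 5 | 1,3-dimethoxy-5-propylbenzene | CCCc1cc(OC)cc(OC)c1
F2 | step 5 | 2-bromo-1,5-dimethoxy-3-propylbenzene | CCCc1cc(OC)cc(OC)c1Br
F3 | step 5 | (2,4-dimethoxy-6-propylphenyl)lithium | [Li]c1c(CCC)cc(OC)cc1OC
F4 | step 5 | 2,4-dimethoxy-6-propylbenzoic acid | CCCc1cc(OC)cc(OC)c1C(=O)O
F5 | step 5 | 2,4-dimethoxy-6-propylbenzoic trifluoroacetic anhydride | CCCc1cc(OC)cc(OC)c1C(=O)OC(=O)C(F)(F)F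
F6 | step 3 | olivetol (5-pentylbenzene-1,3-diol) | CCCCCc1cc(O)cc(O)c1
F7 | step 3 | 2,4-dihydroxy-6-pentylbenzoic acid | CCCCCc1cc(O)cc(O)c1C(=O)O
F8 | step 3 | benzyl 2,4-dihydroxy-6-pentylbenzoate | CCCCCc1cc(O)cc(O)c1C(=O)OCc1ccccc1
F9 | step 3 | benzyl 2-hydroxy-6-pentyl-4-(triisopropylsilyloxy)benzoate | CCCCCc1cc(O[Si](C(C)C)(C(C)C)C(C)C)cc(O)c1C(=O)OCc1ccccc1
F10 | step 3 | benzyl 2-methoxy-6-pentyl-4-(triisopropylsilyloxy)benzoate | CCCCCc1cc(O[Si](C(C)C)(C(C)C)C(C)C)cc(OC)c1C(=O)OCc1ccccc1
F11 | step 4 | hex-2-ynoyl chloride | CCCC#CC(=O)Cl
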